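**Retrosynthetic overview**
- The C7–OAr bond is made last: Mitsunobu coupling of the 7-OH of (S)-pinocembrin with a (7R)-carbinol (inversion). The carbinol comes from chelation-controlled reduction of a 5-benzoyl lactone.
- The γ-lactone (second ring) is closed by SN2 (Mitsunobu) lactonisation with inversion at C6a of a trans-3-hydroxyoxolan-2-ylacetic acid. That hydroxyl comes from a C–Si bond (Fleming–Tamao).
- The oxolane (first ring) is made in one operation by [3+2] annulation of (S)-methyl 3-(dimethylphenylsilyl)pent-4-enoate with phenylglyoxal: C6–C5 and O4–C3a are formed while silicon moves onto C6a.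
- Enabling feature: in the oxolane ring O4–C5–C6–C6a–C3a, C6 is an unsubstituted CH2 and its neighbour C6a carries a heteroatom (lactone O1) next to the ether carbon C3a. This CH2 / C–Si / C–O triad is exactly what an allylsilane annulation leaves. C7 on C5 is a carbonyl-derived carbon, so the aldehyde partner can be a chelating 1,2-dicarbonyl compound.
- Ring order: oxolane (step 2), then lactone (step 5); the chromanone is bought intact. The allylsilane comes from a catalytic asymmetric silyl conjugate addition.

Key step: step 2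

Remark on the chemistry: phenylglyoxal is used as the anhydrous keto-aldehyde, distilled from the commercial monohydrate just before use, and natural (2S)-pinocembrin is taken as commercial. Core positions follow furo[3,2-b]furan-2(3H)-one numbering (O1, C2, C3, C3a, O4, C5, C6, C6a); the benzylic carbon is called C7. In the monocyclic intermediates, oxolane C2, C3 and C5 correspond to C3a, C6a and C5 of the bicycle.

**Step 1**
Reactants: 1 methyl (2E)-penta-2,4-dienoate; 2 2-[dimethyl(phenyl)silyl]-4,4,5,5-tetramethyl-1,3,2-dioxaborolane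
Product: 4 methyl (3S)-3-[dimethyl(phenyl)silyl]pent-4-enoate, via boron enolate 3 (not isolated)
Conditions: CuCl (2 mol %), chiral monodentate NHC·HBF4 (2.2 mol %, enantiomer that gives 3S), NaOtBu (4.4 mol %), THF, −78 °C; then H2O
Reagents that add atoms: none
Why: Enantioselective Cu-catalysed silyl conjugate addition of a silylboronate, in which the NHC–Cu–SiMe2Ph species should add 1,4 (β-attack leads directly to the O-bound enolate) and the ligand sets the C–Si stereocentre as S.

**Step 2**
Reactants: 4 methyl (3S)-3-[dimethyl(phenyl)silyl]pent-4-enoate; 5 phenylglyoxal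
Product: 6 methyl 2-[(2R,3S,5S)-5-benzoyl-3-[dimethyl(phenyl)silyl]oxolan-2-yl]acetate
Conditions: SnCl4 (1.2 equiv), 5 (1.3 equiv), CH2Cl2, −78 → −45 °C; aq. NaHCO3
Reagents that add atoms: none
Why: SnCl4 chelates the two carbonyl oxygens of 5 and the terminal CH2 of 4 adds to the aldehyde carbon on the alkene face anti to silicon (anti-SE′), giving a β-silyl cation bridged by silicon (siliranium ion); silicon thereby shifts from the former C3 of 4 to its neighbour and the tin alkoxide oxygen attacks the carbon that silicon has left. The closest known reaction type is the Lewis acid promoted [3+2] annulation of α-substituted allyl(dimethylphenyl)silanes with aldehydes and with chelating 1,2-dicarbonyl compounds (1,2-silyl shift pathway). The oxolane ring closes by a formally 5-endo opening of the siliranium ion with inversion at the attacked carbon. Oxolane C2 (R) is therefore fixed by inversion of the C–Si stereocentre of 4, C3 (S, silicon trans to the acetate arm) by the suprafacial silyl shift through the E-configured siliranium ion (C–H of the stereocentre eclipsing the alkene), and C5 (S, 2,5-trans) by the antiperiplanar approach that a bulky chelated aldehyde should prefer on the alkene face already chosen by silicon. The step needs ring closure to win over loss of silicon (Sakurai allylation), which the poorly chloride-labile PhMe2Si group at low temperature should secure, and attack at the aldehyde instead of the ketone carbonyl, which the higher electrophilicity of the aldehyde within the chelate should secure.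

**Step 3**
Reactants: 6 methyl 2-[(2R,3S,5S)-5-benzoyl-3-[dimethyl(phenyl)silyl]oxolan-2-yl]acetate
Product: 9 methyl 2-[(2R,3S,5S)-5-benzoyl-3-hydroxyoxolan-2-yl]acetate, via acetoxysilane 7 (not isolated), via silyl ether 8 (not isolated)
Conditions: Hg(OAc)2, AcOOH, AcOH, NaOAc, rt; aq. work-up
Reagents that add atoms: peracetic acid CC(=O)OO
Why: Fleming–Tamao oxidation, in which mercuridesilylation of Si–Ph gives an acetoxysilane that the peracid oxidises with migration of C3 from Si to O with retention; the deactivated benzoyl ring should not be mercurated and the aryl ketone should be slow in Baeyer–Villiger oxidation under buffered conditions.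

**Step 4**
Reactants: 9 methyl 2-[(2R,3S,5S)-5-benzoyl-3-hydroxyoxolan-2-yl]acetate
Product: 11 2-[(2R,3S,5S)-5-benzoyl-3-hydroxyoxolan-2-yl]acetic acid, via trimethylstannyl ester 10 (not isolated)
Conditions: Me3SnOH, ClCH2CH2Cl, 70 °C; 1 M HCl wash
Reagents that add atoms: trimethyltin hydroxide C[Sn](C)(C)O
Why: Trimethyltin hydroxide ester cleavage hydrolyses the methyl ester under nearly neutral conditions, so the base-labile C5 centre next to the benzoyl group and the β-alkoxy ester should not epimerise or eliminate.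

**Step 5**
Reactants: 11 2-[(2R,3S,5S)-5-benzoyl-3-hydroxyoxolan-2-yl]acetic acid
Product: 13 (3aR,5S,6aR)-5-benzoyltetrahydrofuro[3,2-b]furan-2(3H)-one, via oxyphosphonium carboxylate 12 (not isolated)
Conditions: PPh3, DIAD, THF (0.02 M), 0 °C → rt
Reagents that add atoms: none
Why: Intramolecular Mitsunobu lactonisation, in which the C3 hydroxyl is activated as alkoxyphosphonium and displaced by the tethered carboxylate (5-exo-tet SN2, inversion), turning the trans hydroxy acid into the cis-fused γ-lactone with C6a as R.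

**Step 6**
Reactants: 13 (3aR,5S,6aR)-5-benzoyltetrahydrofuro[3,2-b]furan-2(3H)-one
Product: 14 (3aR,5S,6aR)-5-[(R)-hydroxy(phenyl)methyl]tetrahydrofuro[3,2-b]furan-2(3H)-one
Conditions: Zn(BH4)2, Et2O, −30 → 0 °C; aq. NH4Cl
Reagents that add atoms: none
Why: Chelation-controlled ketone reduction (Cram chelate between the ketone oxygen and ring O4), in which hydride arrives from the C5–H side and should give the anti (7R) carbinol, while the lactone is inert to zinc borohydride at this temperature.

**Step 7**
Reactants: 14 (3aR,5S,6aR)-5-[(R)-hydroxy(phenyl)methyl]tetrahydrofuro[3,2-b]furan-2(3H)-one; 15 (2S)-5,7-dihydroxy-2-phenyl-2,3-dihydro-4H-chromen-4-one ((S)-pinocembrin)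
Product: 16 (3aR,5S,6aR)-5-[(S)-{[(2S)-5-hydroxy-4-oxo-2-phenyl-3,4-dihydro-2H-chromen-7-yl]oxy}(phenyl)methyl]tetrahydrofuro[3,2-b]furan-2(3H)-one
Conditions: PPh3, DIAD, THF, 0 °C → rt
Reagents that add atoms: none
Why: Mitsunobu etherification with the acidic 7-OH of pinocembrin (the 5-OH is held in the hydrogen bond to C4=O) should proceed by SN2 with inversion at the benzylic carbon, converting 7R-OH into the 7S aryl ether under neutral conditions that spare the lactone and the flavanone C2 centre.

**Compound list**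
1 | methyl (2E)-penta-2,4-dienoate | C=C/C=C/C(=O)OC | starting material
2 | 2-[dimethyl(phenyl)silyl]-4,4,5,5-tetramethyl-1,3,2-dioxaborolane | C[Si](C)(c1ccccc1)B1OC(C)(C)C(C)(C)O1 | starting material
3 | pinacolboron enolate of 4 (O-boryl ketene acetal, 3R) | COC(=C[C@@H](C=C)[Si](C)(C)c1ccccc1)OB1OC(C)(C)C(C)(C)O1 | intermediate
4 | methyl (3S)-3-[dimethyl(phenyl)silyl]pent-4-enoate | COC(=O)C[C@@H](C=C)[Si](C)(C)c1ccccc1 | intermediate
5 | phenylglyoxal (2-oxo-2-phenylacetaldehyde) | O=CC(=O)c1ccccc1 | starting material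
6 | methyl 2-[(2R,3S,5S)-5-benzoyl-3-[dimethyl(phenyl)silyl]oxolan-2-yl]acetate | COC(=O)C[C@H]1O[C@H](C(=O)c2ccccc2)C[C@@H]1[Si](C)(C)c1ccccc1 | intermediate
7 | methyl 2-[(2R,3S,5S)-3-[acetoxy(dimethyl)silyl]-5-benzoyloxolan-2-yl]acetate | COC(=O)C[C@H]1O[C@H](C(=O)c2ccccc2)C[C@@H]1[Si](C)(C)OC(C)=O | intermediate
8 | methyl 2-[(2R,3S,5S)-3-{[acetoxy(dimethyl)silyl]oxy}-5-benzoyloxolan-2-yl]acetate | COC(=O)C[C@H]1O[C@H](C(=O)c2ccccc2)C[C@@H]1O[Si](C)(C)OC(C)=O | intermediate
9 | methyl 2-[(2R,3S,5S)-5-benzoyl-3-hydroxyoxolan-2-yl]acetate | COC(=O)C[C@H]1O[C@H](C(=O)c2ccccc2)C[C@@H]1O | intermediate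
10 | trimethylstannyl 2-[(2R,3S,5S)-5-benzoyl-3-hydroxyoxolan-2-yl]acetate | C[Sn](C)(C)OC(=O)C[C@H]1O[C@H](C(=O)c2ccccc2)C[C@@H]1O | intermediate
11 | 2-[(2R,3S,5S)-5-benzoyl-3-hydroxyoxolan-2-yl]acetic acid | OC(=O)C[C@H]1O[C@H](C(=O)c2ccccc2)C[C@@H]1O | intermediate
12 | 2-[(2R,3S,5S)-5-benzoyl-3-(triphenylphosphoniooxy)oxolan-2-yl]acetate (zwitterion) | [O-]C(=O)C[C@H]1O[C@H](C(=O)c2ccccc2)C[C@@H]1O[P+](c1ccccc1)(c1ccccc1)c1ccccc1 | intermediate
13 | (3aR,5S,6aR)-5-benzoyltetrahydrofuro[3,2-b]furan-2(3H)-one | O=C1C[C@H]2O[C@H](C(=O)c3ccccc3)C[C@H]2O1 | intermediate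
14 | (3aR,5S,6aR)-5-[(R)-hydroxy(phenyl)methyl]tetrahydrofuro[3,2-b]furan-2(3H)-one | O=C1C[C@H]2O[C@H]([C@H](O)c3ccccc3)C[C@H]2O1 | intermediate
15 | (2S)-5,7-dihydroxy-2-phenyl-2,3-dihydro-4H-chromen-4-one ((S)-pinocembrin) | Oc1cc(O)c2c(c1)O[C@H](c1ccccc1)CC2=O | starting material
16 | (3aR,5S,6aR)-5-[(S)-{[(2S)-5-hydroxy-4-oxo-2-phenyl-3,4-dihydro-2H-chromen-7-yl]oxy}(phenyl)methyl]tetrahydrofuro[3,2-b]furan-2(3H)-one | O=C1C[C@H]2O[C@H]([C@@H](Oc3cc(O)c4c(c3)O[C@H](c3ccccc3)CC4=O)c3ccccc3)C[C@H]2O1 | target

Total step count: 7. Longest linear sequence: 7 steps (1 → 4 → 6 → 9 → 11 → 13 → 14 → 16).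

**Steps most likely to fail**

Step 2. The β-silyl cation may lose silicon to chloride (Sakurai-type allylation) faster than the silyl shift and ring closure. The aldehyde may also react outside the chelate, so that the 2,5-relationship forms without control. A minor 2,5-cis isomer would not be lost, because C5 of 13 lies next to the benzoyl group and could be equilibrated to the exo isomer. The fallback forms the two bonds one after the other; it sets out from 4 and comes back at 13. Compound 4 and 5 are combined with TiCl4 in CH2Cl2 at −78 → 0 °C in a deliberate Hosomi–Sakurai allylation (anti-SE′, same chelated C–C bond-forming geometry) to give methyl (3E,6S)-6-hydroxy-7-oxo-7-phenylhept-3-enoate F1. A 5-endo-trig iodoetherification (I2, NaHCO3, MeCN, 0 °C) of this E-homoallylic alcohol should give the 2,5-trans, 2,3-trans iodide methyl 2-[(2R,3S,5S)-5-benzoyl-3-iodooxolan-2-yl]acetate F2 by anti addition. Trimethyltin hydroxide cleavage of the ester gives 2-[(2R,3S,5S)-5-benzoyl-3-iodooxolan-2-yl]acetic acid F3, whose carboxylate displaces iodide with inversion (NaHCO3, DMF, 50 °C) to give 13.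

Step 1. The silylcopper species may add 1,6 at the unsubstituted diene terminus, and enantiofacial discrimination on this small dienoate may be insufficient. The fallback uses an auxiliary and a carbon nucleophile; it sets out from 2 and comes back at 4.
- Copper-catalysed syn protosilylation of methyl propiolate with 2 (CuCl, PPh3, NaOtBu cat., MeOH, THF) gives methyl (2E)-3-[dimethyl(phenyl)silyl]prop-2-enoate F4.
- Saponification (LiOH, THF/H2O) gives (2E)-3-[dimethyl(phenyl)silyl]prop-2-enoic acid F5.
- Mixed-anhydride acylation (PivCl, Et3N; lithiated (4R)-4-phenyloxazolidin-2-one) gives (4R)-3-{(2E)-3-[dimethyl(phenyl)silyl]prop-2-enoyl}-4-phenyl-1,3-oxazolidin-2-one F6.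
- Copper-mediated conjugate addition of vinylmagnesium bromide (CuBr·SMe2, THF, −40 °C), anti to the phenyl group of the chelated s-cis imide, should give (4R)-3-{(3S)-3-[dimethyl(phenyl)silyl]pent-4-enoyl}-4-phenyl-1,3-oxazolidin-2-one F7.
- Methanolysis (NaOMe, MeOH, 0 °C) releases 4.

Step 3. The peracid may oxidise the α-alkoxy aryl ketone (Baeyer–Villiger migration of the α-alkoxyalkyl group) while C–Si oxidation at the hindered ring carbon is slow. The fallback carries the ketone through the oxidation at the carbinol level; it sets out from 6 and comes back at 9. Reduction of 6 with Zn(BH4)2 gives methyl 2-[(2R,3S,5S)-3-[dimethyl(phenyl)silyl]-5-[(R)-hydroxy(phenyl)methyl]oxolan-2-yl]acetate F8; the configuration at the new carbinol is of no consequence here. Fleming–Tamao oxidation as in step 3 gives methyl 2-[(2R,3S,5S)-3-hydroxy-5-[(R)-hydroxy(phenyl)methyl]oxolan-2-yl]acetate F9. Chemoselective oxidation of the benzylic alcohol with activated MnO2 (CH2Cl2, rt) restores the ketone and gives 9.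

**Further compounds**
F1 | step 2 | methyl (3E,6S)-6-hydroxy-7-oxo-7-phenylhept-3-enoate | COC(=O)C/C=C/C[C@H](O)C(=O)c1ccccc1
F2 | step 2 | methyl 2-[(2R,3S,5S)-5-benzoyl-3-iodooxolan-2-yl]acetate | COC(=O)C[C@H]1O[C@H](C(=O)c2ccccc2)C[C@@H]1I
F3 | step 2 | 2-[(2R,3S,5S)-5-benzoyl-3-iodooxolan-2-yl]acetic acid | OC(=O)C[C@H]1O[C@H](C(=O)c2ccccc2)C[C@@H]1I
F4 | step 1 | methyl (2E)-3-[dimethyl(phenyl)silyl]prop-2-enoate | COC(=O)/C=C/[Si](C)(C)c1ccccc1
F5 | step 1 | (2E)-3-[dimethyl(phenyl)silyl]prop-2-enoic acid | OC(=O)/C=C/[Si](C)(C)c1ccccc1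
F6 | step 1 | (4R)-3-{(2E)-3-[dimethyl(phenyl)silyl]prop-2-enoyl}-4-phenyl-1,3-oxazolidin-2-one | O=C1OC[C@@H](c2ccccc2)N1C(=O)/C=C/[Si](C)(C)c1ccccc1
F7 | step 1 | (4R)-3-{(3S)-3-[dimethyl(phenyl)silyl]pent-4-enoyl}-4-phenyl-1,3-oxazolidin-2-one | O=C1OC[C@@H](c2ccccc2)N1C(=O)C[C@@H](C=C)[Si](C)(C)c1ccccc1
F8 | step 3 | methyl 2-[(2R,3S,5S)-3-[dimethyl(phenyl)silyl]-5-[(R)-hydroxy(phenyl)methyl]oxolan-2-yl]acetate | COC(=O)C[C@H]1O[C@H]([C@H](O)c2ccccc2)C[C@@H]1[Si](C)(C)c1ccccc1
F9 | step 3 | methyl 2-[(2R,3S,5S)-3-hydroxy-5-[(R)-hydroxy(phenyl)methyl]oxolan-2-yl]acetate | COC(=O)C[C@H]1O[C@H]([C@H](O)c2ccccc2)C[C@@H]1O
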